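## Retrosynthetic overview
1. Target **14** (mollicellin B, a depsidone) is opened at the aryl ester to hydroxy-acid **13**. The seven-membered lactone is closed last (Step 12). **13** comes from the fully protected diaryl ether **12** by one TFA step that removes the t-Bu ester and both MOM ethers.
2. The diaryl ether C–O bond in **12** is made by a proposed new dehydrative phenol/phenol coupling (Step 10) between ring-A salicylaldehyde **11** and the ring-B chromanone phenol **7**.
3. Ring B (**7**) comes from orcinol. The order is Friedel–Crafts acetylation, regioselective 4-O-benzylation, Elbs para-hydroxylation (which installs the future ester oxygen), MOM protection, Kabbe chromanone formation, then hydrogenolysis. Ring A (**11**) comes from orsellinic acid by t-Bu ester formation, 4-O-MOM protection and Casnati ortho-formylation.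
4. Rings form in this order: the chromanone (Step 5), then the diaryl ether (Step 10), then the seven-membered lactone (Step 12).

**Assumptions.**
- The target SMILES has no stereocentres (the chromanone C2 carries two methyls), so there is no enantiomer to control and nothing can be scrambled.
- Orcinol and orsellinic acid are taken as commercial.
- Numbered compounds are substrates and intermediates. Small reagents are given by name and SMILES in the "Reagents" line.

---

## Route

**Step 1**
Reactants: **1** orcinol (5-methylbenzene-1,3-diol)
Product: **2** 1-(2,4-dihydroxy-6-methylphenyl)ethan-1-one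
Conditions: AcOH, BF3·OEt2, 85 °C
Reagents that add atoms: acetic acid, CC(=O)O
Why: BF3-mediated Friedel–Crafts acetylation of orcinol at C4 (para to one OH, ortho to the other OH and the methyl). C4 and C6 are equivalent, so there is no regio-issue, and the 2-OH is chelated to the C=O. No stereocentre.

**Step 2**
Reactants: **2**
Product: **3** 1-(4-(benzyloxy)-2-hydroxy-6-methylphenyl)ethan-1-one
Conditions: BnBr (1.05 equiv), CsHCO3, MeCN, 70 °C
Reagents that add atoms: benzyl bromide, BrCc1ccccc1
Why: The 4-OH is para to the carbonyl and more acidic, and the 2-OH is locked in an H-bond, so mild-base alkylation is selective for 4-O (Williamson ether synthesis).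

**Step 3**
Reactants: **3**
Product: **4** 1-(4-(benzyloxy)-2,5-dihydroxy-6-methylphenyl)ethan-1-one
Conditions: (a) K2S2O8, aq. NaOH, pyridine, 0 °C→rt, 24 h; (b) aq. HCl, EtOH, 60 °C (sulfate hydrolysis)
Reagents that add atoms: potassium persulfate (oxygen source), [K+].[K+].[O-]S(=O)(=O)OOS(=O)(=O)[O-]
Why: Elbs persulfate oxidation puts OH para to the phenolate (C5), the only free para position. This C5–OH becomes the ester-bearing oxygen of ring B.

**Step 4**
Reactants: **4**
Product: **5** 1-(4-(benzyloxy)-2-hydroxy-5-(methoxymethoxy)-6-methylphenyl)ethan-1-one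
Conditions: MOMCl, iPr2NEt, CH2Cl2, 0 °C, N2
Reagents that add atoms: chloromethyl methyl ether, ClCOC
Why: The chelated 2-OH is unreactive, so MOM goes only on the 5-OH. This also removes the oxidation-prone hydroquinone (2-OH/5-OH para).

**Step 5**
Reactants: **5**
Product: **6** 7-(benzyloxy)-6-(methoxymethoxy)-2,2,5-trimethylchroman-4-one
Conditions: acetone (5 equiv), pyrrolidine (0.5 equiv), 4 Å MS, toluene, 80 °C
Reagents that add atoms: acetone, CC(C)=O (supplies the C(CH3)2 carbon)
Why: Kabbe condensation. An enamine or aldol of acetone with the aryl methyl ketone is followed by intramolecular oxa-Michael closure to the 2,2-dimethylchromanone. The ring closure is the only step that creates a new sp3 carbon (C2), which is symmetric (two methyls).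

**Step 6**
Reactants: **6**
Product: **7** 7-hydroxy-6-(methoxymethoxy)-2,2,5-trimethylchroman-4-one
Conditions: H2 (1 atm), 10% Pd/C, EtOAc, rt, 2 h
Reagents that add atoms: none (H2 only; the Bn group is lost as toluene)
Why: Hydrogenolysis of the aryl benzyl ether. The MOM acetal and the aryl ketone survive neutral, short hydrogenation.

**Step 7**
Reactants: **8** orsellinic acid (2,4-dihydroxy-6-methylbenzoic acid)
Product: **9** tert-butyl 2,4-dihydroxy-6-methylbenzoate
Conditions: tBuOC(=NH)CCl3 (3 equiv), BF3·OEt2 (cat.), CH2Cl2/cyclohexane, rt
Reagents that add atoms: tert-butyl trichloroacetimidate, CC(C)(C)OC(=N)C(Cl)(Cl)Cl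
Why: Acid-catalysed O-tert-butylation of the carboxylic acid through a t-Bu cation equivalent. It is not hindered by the 2,6-disubstitution, and it gives an ester that TFA can remove later.

**Step 8**
Reactants: **9**
Product: **10** tert-butyl 2-hydroxy-4-(methoxymethoxy)-6-methylbenzoate
Conditions: MOMCl (1.05 equiv), iPr2NEt, CH2Cl2, 0 °C→rt
Reagents that add atoms: ClCOC (chloromethyl methyl ether)
Why: The 2-OH is chelated to the ester C=O, so only the 4-OH is alkylated (MOM protection).

**Step 9**
Reactants: **10**
Product: **11** tert-butyl 3-formyl-2-hydroxy-4-(methoxymethoxy)-6-methylbenzoate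
Conditions: MgCl2, Et3N, (CH2O)n, THF, reflux
Reagents that add atoms: paraformaldehyde, C=O (supplies the CHO carbon)
Why: Casnati–Skerlj ortho-formylation. The Mg phenoxide directs formylation ortho to the 2-O⁻; C1 is blocked, so only C3 reacts.

**Step 10**
Reactants: **11** (1.0 equiv) and **7** (1.3 equiv)
Product: **12** tert-butyl 3-formyl-4-(methoxymethoxy)-6-methyl-2-((6-(methoxymethoxy)-2,2,5-trimethyl-4-oxochroman-7-yl)oxy)benzoate
Conditions: 2-chloro-1,3-bis(2,6-diisopropylphenyl)imidazolium chloride (1.5 equiv), iPr2NEt (3 equiv), toluene, 80→110 °C, 12 h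
Reagents that add atoms: none (the imidazolium activator leaves as 1,3-bis(2,6-diisopropylphenyl)imidazol-2-one). Activator SMILES: Clc1n(c2c(C(C)C)cccc2C(C)C)cc[n+]1c1c(C(C)C)cccc1C(C)C.[Cl-]
Why: Proposed new method: direct dehydrative diaryl-ether formation from two phenols (a PhenoFluor-type deoxyfunctionalisation with a phenoxide as the nucleophile instead of fluoride).
- Mechanism: the acidic salicylaldehyde/salicylate phenol **11** adds to the 2-chloroimidazolium to give an aryl-oxy-imidazolium (uronium-type) leaving group. The ipso carbon is activated by the ortho CHO and CO2tBu. The phenoxide of **7** (para to its C=O, so acidic and nucleophilic) attacks ipso in a concerted SNAr. The C–O bond to the imidazolone is broken, and formation of the strong urea C=O drives the reaction.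
- Closest known reaction: PhenoFluor deoxyfluorination (concerted SNAr via an aryl uronium) combined with ordinary SNAr diaryl-ether synthesis.
- Either phenol could be the one activated; both pathways give the same C2(ring A)–O–C7(ring B) connection. No stereocentre is involved.

**Step 11**
Reactants: **12**
Product: **13** 2-((6-hydroxy-2,2,5-trimethyl-4-oxochroman-7-yl)oxy)-3-formyl-4-hydroxy-6-methylbenzoic acid
Conditions: TFA/CH2Cl2/H2O (10:10:1), rt, 12 h
Reagents that add atoms: none (only H added)
Why: Acidolysis removes the t-Bu ester and both MOM ethers in one step. The chromanone and aldehyde are acid-stable, and the ring-B MOM ether is electron-rich and cleaves readily.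

**Step 12**
Reactants: **13**
Product: **14** mollicellin B (target)
Conditions: TFAA (3 equiv), CH2Cl2, 0 °C→rt, 3 h; then NaHCO3/MeOH work-up
Reagents that add atoms: none (TFAA, FC(F)(F)C(=O)OC(=O)C(F)(F)F, only activates; transient trifluoroacetates are cleaved in work-up)
Why: Mixed-anhydride activation of the acid followed by intramolecular acylation of the ring-B 6-OH closes the seven-membered depsidone lactone. Proximity is enforced by the diaryl ether (a standard depsidone closure). The aldehyde-chelated 4-OH is the only other free phenol and is unreactive.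

---

## Compound list
1 | orcinol | Cc1cc(O)cc(O)c1 | starting material
2 | 1-(2,4-dihydroxy-6-methylphenyl)ethanone | CC(=O)c1c(C)cc(O)cc1O | intermediate
3 | 1-(4-benzyloxy-2-hydroxy-6-methylphenyl)ethanone | CC(=O)c1c(C)cc(OCc2ccccc2)cc1O | intermediate
4 | 1-(4-benzyloxy-2,5-dihydroxy-6-methylphenyl)ethanone | CC(=O)c1c(O)cc(OCc2ccccc2)c(O)c1C | intermediate
5 | 1-(4-benzyloxy-2-hydroxy-5-MOMO-6-methylphenyl)ethanone | CC(=O)c1c(O)cc(OCc2ccccc2)c(OCOC)c1C | intermediate
6 | 7-benzyloxy-6-MOMO-2,2,5-trimethylchroman-4-one | CC1(C)CC(=O)c2c(C)c(OCOC)c(OCc3ccccc3)cc2O1 | intermediate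
7 | 7-hydroxy-6-MOMO-2,2,5-trimethylchroman-4-one | CC1(C)CC(=O)c2c(C)c(OCOC)c(O)cc2O1 | intermediate
8 | orsellinic acid | Cc1cc(O)cc(O)c1C(=O)O | starting material
9 | tert-butyl 2,4-dihydroxy-6-methylbenzoate | Cc1cc(O)cc(O)c1C(=O)OC(C)(C)C | intermediate
10 | tert-butyl 2-hydroxy-4-MOMO-6-methylbenzoate | Cc1cc(OCOC)cc(O)c1C(=O)OC(C)(C)C | intermediate
11 | tert-butyl 3-formyl-2-hydroxy-4-MOMO-6-methylbenzoate | Cc1cc(OCOC)c(C=O)c(O)c1C(=O)OC(C)(C)C | intermediate
12 | protected diaryl ether (tBu ester, two MOM) | CC1(C)CC(=O)c2c(C)c(OCOC)c(Oc3c(C=O)c(OCOC)cc(C)c3C(=O)OC(C)(C)C)cc2O1 | intermediate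
13 | diaryl ether hydroxy-acid | CC1(C)CC(=O)c2c(C)c(O)c(Oc3c(C=O)c(O)cc(C)c3C(=O)O)cc2O1 | intermediate
14 | mollicellin B (achiral) | Cc1cc(O)c(C=O)c2c1C(=O)Oc1c(cc3c(c1C)C(=O)CC(C)(C)O3)O2 | target

---

**Total steps:** 12 (ring B branch 6, ring A branch 3, then coupling, global deprotection and lactonisation).
**Longest linear sequence:** 9 steps (orcinol → 2 → 3 → 4 → 5 → 6 → 7 → 12 → 13 → 14).

**Three steps most likely to fail**

1. **Step 10 (proposed new dehydrative diaryl-ether coupling).** The phenoxide may attack the imidazolium C2 reversibly instead of the hindered ipso carbon, which is flanked by CHO and CO2tBu.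
   - Fallback: convert **11** to its aryl triflate (Tf2O, pyridine), then Pd-catalysed C–O coupling with **7** (Pd2(dba)3/tBuBrettPhos, Cs2CO3, toluene). This is known two-step chemistry that does not use an aryl-uronium intermediate.
2. **Step 3 (Elbs oxidation).** The C5 position is flanked by the methyl and the OBn group, and Elbs yields are usually modest.
   - Fallback: Teuber oxidation of **3** with Fremy's salt to the p-quinone, then Na2S2O4 reduction to hydroquinone **4**. This is a radical, non-SN2 hydroxylation.
3. **Step 12 (lactonisation onto the hindered 6-OH, which is flanked by methyl and the aryl ether).**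
   - Fallback: change the ring-A carboxyl handle. Repeat Steps 7–11 starting from methyl orsellinate to give the hydroxy methyl ester, then close the lactone by Me3Al-mediated intramolecular transesterification through the aluminium phenoxide, instead of by carboxylic-acid activation.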